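A direct plan would brominate the TIPS-protected ring B propiophenone A1 at C8 with CuBr2 to give the racemic α-bromo ketone A2, and would displace the bromide of A2 with the ring A phenol (1 below) to give the racemic 8-aryloxy ketone A3. A ketoreductase would reduce A3 under dynamic kinetic resolution to the (7S,8S)-alcohol A4. The derived acetate A5 would then be deoxygenated through the para-quinone methide A6 with fluoride and borohydride.
- The enzymatic dynamic reduction would be weakest: the only stereocentre of the target would depend on an enzyme not yet known to accept an acyclic ketone between two bulky groups, and on racemisation outrunning reduction.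
- The C7 oxygen would go in and out (protect, reduce, acetylate, deoxygenate) for no gain in complexity, and the C7 centre would be discarded.
- The quinone methide reduction would risk the latest material: A6 could tautomerise to the 7,8-enol ether and erase C8, or lose the ring A phenoxide, and borane could attack the allyl group.

**Plan of the new route**
- The retrosynthesis cuts the C7–C1 bond to ring B last and the C8–O bond to ring A first; C8 with its O, CH3 and H is bought as methyl (R)-lactate.
- Enabling feature: C7 is a bare CH2 between C8 and C1 of ring B, and C1 is para to the phenol oxygen. Both ends therefore exist as halides: a lactate-derived primary bromide and 4-bromoguaiacol.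
- These two electrophilic carbons would be joined by a nickel-catalysed reductive cross-electrophile coupling, a union of like polarity through a C7 radical.
- Neither ring is built; ring A is attached to the chain first and ring B last, the reverse of the direct plan.
- C8 is set once, by SN2 inversion at the ester-activated lactate carbon. C7 never bears oxygen, so no ketone, no enzymatic reduction, no acetate leaving group and no quinone methide arise.

Key step: step 5

Remark: neolignan numbering is used for the chain (C7 = CH2 on ring B, C8 = stereocentre, C9 = methyl). Ring A is the 4-allyl-2,6-dimethoxyphenyl ring and ring B the 4-hydroxy-3-methoxyphenyl ring. The stereocentre of the target is read from the SMILES as S.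

Step 1
Reactants: 1 4-allyl-2,6-dimethoxyphenol; 2 methyl (R)-lactate
Product: 3 methyl (2S)-2-(4-allyl-2,6-dimethoxyphenoxy)propanoate
Conditions: PPh3 (1.3 equiv), DIAD (1.3 equiv), THF, 0 °C to rt
Reagents that add atoms: none
Why: Mitsunobu reaction, in which the alkoxyphosphonium ion of the lactate is displaced by the phenoxide in an SN2 step accelerated by the adjacent ester, so that C8 is set as S by inversion of the R carbinol even with a 2,6-disubstituted phenol, while the allyl group is inert.

Step 2
Reactants: 3 methyl (2S)-2-(4-allyl-2,6-dimethoxyphenoxy)propanoate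
Product: 4 (2S)-2-(4-allyl-2,6-dimethoxyphenoxy)propan-1-ol
Conditions: LiAlH4 (1.0 equiv), THF, 0 °C
Reagents that add atoms: none
Why: Hydride reduction of an ester to the primary alcohol at 0 °C touches neither the aryl ether, the allyl group nor the C8–H bond, so the S configuration is carried over.

Step 3
Reactants: 4 (2S)-2-(4-allyl-2,6-dimethoxyphenoxy)propan-1-ol
Product: 5 5-allyl-2-{[(2S)-1-bromopropan-2-yl]oxy}-1,3-dimethoxybenzene
Conditions: CBr4 (1.3 equiv), PPh3 (1.3 equiv), CH2Cl2, 0 °C
Reagents that add atoms: carbon tetrabromide, BrC(Br)(Br)Br
Why: Appel reaction, in which bromide displaces the primary alkoxyphosphonium group at C7 only, so that C8, one atom away, keeps its configuration and the neutral conditions spare the allyl group.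

Step 4
Reactants: 6 4-bromo-2-methoxyphenol
Product: 7 4-bromo-2-methoxyphenyl acetate
Conditions: Ac2O (1.5 equiv), DMAP (cat.), pyridine, rt
Reagents that add atoms: acetic anhydride, CC(=O)OC(C)=O
Why: DMAP-catalysed O-acetylation of a phenol masks the acidic O–H and replaces a strong para donor by a weak acceptor, which should speed oxidative addition of nickel into the C–Br bond in step 5.

Step 5
Reactants: 5 5-allyl-2-{[(2S)-1-bromopropan-2-yl]oxy}-1,3-dimethoxybenzene; 7 4-bromo-2-methoxyphenyl acetate (1.3 equiv)
Product: 9 4-[(2S)-2-(4-allyl-2,6-dimethoxyphenoxy)propyl]-2-methoxyphenol, via coupled aryl acetate 8 (not isolated)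
Conditions: NiI2 (10 mol%), 4,4'-dimethoxy-2,2'-bipyridine (10 mol%), NaI (25 mol%), pyridine (10 mol%), Mn powder (2 equiv), DMPU, 60 °C; filter through silica, then K2CO3 (20 mol%), MeOH, rt; aq. NH4Cl
Reagents that add atoms: none
Why: Nickel-catalysed reductive cross-electrophile coupling: zerovalent nickel–bipyridine adds oxidatively to the sp2 C–Br bond of 7, low-valent nickel turns the primary bromide 5 (partly exchanged to the iodide by NaI) into the C7 radical, this radical is captured by the aryl nickel bromide (divalent nickel) to give an aryl(alkyl) complex of trivalent nickel that forms the C7–C1 bond by reductive elimination, Mn returns nickel to its low-valent state, and K2CO3 in methanol then transesterifies the aryl acetate of 8 to the phenol. The closest known reaction type is the bipyridine–nickel reductive coupling of aryl bromides with primary alkyl bromides in amide solvents, which tolerates esters, aryl acetates, ethers and remote alkenes. No ring closes and no stereocentre is formed; C8 lies next to the radical centre but none of its four bonds is broken, so its S configuration should persist. The step needs cross-coupling over homo-coupling, which the two different activation modes (two-electron oxidative addition for the aryl bromide, halogen abstraction for the alkyl bromide) and the acetoxy-accelerated oxidative addition should secure. It also needs capture of the C7 radical by nickel to outrun loss of the ring A aryloxy group, which is favoured by the unstabilised primary radical, by a reductant that does not insert into the C–Br bond (so no β-aryloxy alkylmetal prone to elimination forms) and by fast reductive elimination from trivalent nickel. The allyl group cannot be reached by the C7 radical across the para-substituted ring A and should survive as long as little nickel hydride forms.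

**Compound list**
1 | 4-allyl-2,6-dimethoxyphenol | C=CCc1cc(OC)c(O)c(OC)c1 | starting material
2 | methyl (R)-lactate, methyl (2R)-2-hydroxypropanoate | C[C@@H](O)C(=O)OC | starting material
3 | methyl (2S)-2-(4-allyl-2,6-dimethoxyphenoxy)propanoate | C=CCc1cc(OC)c(O[C@@H](C)C(=O)OC)c(OC)c1 | intermediate
4 | (2S)-2-(4-allyl-2,6-dimethoxyphenoxy)propan-1-ol | C=CCc1cc(OC)c(O[C@@H](C)CO)c(OC)c1 | intermediate
5 | 5-allyl-2-{[(2S)-1-bromopropan-2-yl]oxy}-1,3-dimethoxybenzene | C=CCc1cc(OC)c(O[C@@H](C)CBr)c(OC)c1 | intermediate
6 | 4-bromo-2-methoxyphenol | COc1cc(Br)ccc1O | starting material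
7 | 4-bromo-2-methoxyphenyl acetate | COc1cc(Br)ccc1OC(C)=O | intermediate
8 | 4-[(2S)-2-(4-allyl-2,6-dimethoxyphenoxy)propyl]-2-methoxyphenyl acetate | C=CCc1cc(OC)c(O[C@@H](C)Cc2ccc(OC(C)=O)c(OC)c2)c(OC)c1 | intermediate
9 | 4-[(2S)-2-(4-allyl-2,6-dimethoxyphenoxy)propyl]-2-methoxyphenol | C=CCc1cc(OC)c(O[C@@H](C)Cc2ccc(O)c(OC)c2)c(OC)c1 | target

**Totals**
Total step count: 5. Longest linear sequence: 4 (steps 1, 2, 3 and 5); step 4 is a one-step side branch.

**Steps most likely to fail**

Step 5 (key step). The C7 radical or the alkylnickel species may fragment with loss of the ring A aryloxy group before the C–C bond forms. The two bromides may also homo-couple, and nickel hydride may move the allyl double bond into conjugation. The fallback is a polar copper-catalysed coupling that forms no radical at C7; it sets out from 5 and 6. Phenol 6 would be silylated (TBSCl, imidazole, DMF) to (4-bromo-2-methoxyphenoxy)(tert-butyl)dimethylsilane F1. F1 would be converted with Mg turnings in THF into [4-(tert-butyldimethylsilyloxy)-3-methoxyphenyl]magnesium bromide F2. F2 would be coupled with bromide 5 under Li2CuCl4 catalysis (THF/NMP, 0 °C to rt), an SN2-type substitution at the primary carbon by the aryl cuprate, to give tert-butyl{4-[(2S)-2-(4-allyl-2,6-dimethoxyphenoxy)propyl]-2-methoxyphenoxy}dimethylsilane F3. Bu4NF in THF would then cleave the silyl ether, and the fallback comes back to the route at 9.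

Step 1. Displacement by the di-ortho-substituted phenoxide may be slow, which would let the reduced azodicarboxylate be alkylated instead, and configurational purity at the α-ester carbon may be partly lost. The fallback separates activation from displacement; it sets out from 1 and 2. Lactate 2 would be converted (Tf2O, 2,6-lutidine, CH2Cl2, −78 °C) into methyl (2R)-2-{[(trifluoromethyl)sulfonyl]oxy}propanoate F4. The caesium phenoxide of 1 (Cs2CO3, MeCN, −20 °C to rt) would displace the triflate with inversion in a Williamson-type SN2 reaction, and the fallback comes back to the route at 3.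

Step 3. At the alkoxyphosphonium stage a ring A methoxy oxygen or the ether oxygen may take part in the ionisation, which would lead to migration of the aryloxy group or to cyclisation with loss of a methyl group. The fallback buys the C–Br bond; it sets out from 1 and bypasses 3 and 4. A Mitsunobu reaction of 1 with commercial (2R)-1-bromopropan-2-ol F5 (PPh3, DIAD, toluene, 0 °C to rt) should give the bromide directly with inversion at C8, and the fallback comes back to the route at 5.

**Further compounds**
F1 | step 5 | (4-bromo-2-methoxyphenoxy)(tert-butyl)dimethylsilane | COc1cc(Br)ccc1O[Si](C)(C)C(C)(C)C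
F2 | step 5 | [4-(tert-butyldimethylsilyloxy)-3-methoxyphenyl]magnesium bromide | COc1cc([Mg]Br)ccc1O[Si](C)(C)C(C)(C)C
F3 | step 5 | tert-butyl{4-[(2S)-2-(4-allyl-2,6-dimethoxyphenoxy)propyl]-2-methoxyphenoxy}dimethylsilane | C=CCc1cc(OC)c(O[C@@H](C)Cc2ccc(O[Si](C)(C)C(C)(C)C)c(OC)c2)c(OC)c1
F4 | step 1 | methyl (2R)-2-{[(trifluoromethyl)sulfonyl]oxy}propanoate | C[C@@H](OS(=O)(=O)C(F)(F)F)C(=O)OC
F5 | step 3 | (2R)-1-bromopropan-2-ol | C[C@@H](O)CBr
A1 | direct plan | 1-[3-methoxy-4-(triisopropylsilyloxy)phenyl]propan-1-one | CCC(=O)c1ccc(O[Si](C(C)C)(C(C)C)C(C)C)c(OC)c1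
A2 | direct plan | rac-2-bromo-1-[3-methoxy-4-(triisopropylsilyloxy)phenyl]propan-1-one | CC(Br)C(=O)c1ccc(O[Si](C(C)C)(C(C)C)C(C)C)c(OC)c1
A3 | direct plan | rac-2-(4-allyl-2,6-dimethoxyphenoxy)-1-[3-methoxy-4-(triisopropylsilyloxy)phenyl]propan-1-one | C=CCc1cc(OC)c(OC(C)C(=O)c2ccc(O[Si](C(C)C)(C(C)C)C(C)C)c(OC)c2)c(OC)c1
A4 | direct plan | (1S,2S)-2-(4-allyl-2,6-dimethoxyphenoxy)-1-[3-methoxy-4-(triisopropylsilyloxy)phenyl]propan-1-ol | C=CCc1cc(OC)c(O[C@@H](C)[C@@H](O)c2ccc(O[Si](C(C)C)(C(C)C)C(C)C)c(OC)c2)c(OC)c1
A5 | direct plan | (1S,2S)-2-(4-allyl-2,6-dimethoxyphenoxy)-1-[3-methoxy-4-(triisopropylsilyloxy)phenyl]propyl acetate | C=CCc1cc(OC)c(O[C@@H](C)[C@@H](OC(C)=O)c2ccc(O[Si](C(C)C)(C(C)C)C(C)C)c(OC)c2)c(OC)c1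
A6 | direct plan | 4-[(2S)-2-(4-allyl-2,6-dimethoxyphenoxy)propylidene]-2-methoxycyclohexa-2,5-dien-1-one | C=CCc1cc(OC)c(O[C@@H](C)C=C2C=CC(=O)C(OC)=C2)c(OC)c1
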